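(The runs stem from a simulated flask with constants of no real substance; scatter was added.)

The meeting opened on a one-step world, substrate and reagent giving target, and dropped it at once, since the zeta run shows isomer of the product beside target at its first reading. Writing q and p for the fractions of the substrate charge standing as isomer and as target, the secretary noted q/p = 0.546 at 0.667 min.

| flask | substrate | reagent | free catalyst | remark | time |
|---|---|---|---|---|---|
| zeta | 0.20 mM | 0.65 equiv | 0.14 mol% | run made earlier |  |
| theta | 0.20 mM | 0.98 equiv | 0.14 mol% | run made earlier |  |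
| delta | 0.20 mM | 1.3 equiv | 0.21 mol% | run made earlier |  |
| flask | 0.20 mM | 1.30 equiv | 0.14 mol% |  | 10 min |

| run | time / min | isomer of the product / % | target / % |
|---|---|---|---|
| zeta | 0.667 | 11.9 | 21.8 |
| zeta | 1.00 | 14.7 | 22.2 |
| zeta | 1.33 | 17.3 | 21.3 |
| zeta | 2.50 | 23.4 | 17.5 |
| zeta | 3.00 | 25.2 | 15.1 |
| zeta | 5.00 | 30.2 | 10.0 |
| zeta | 8.00 | 36.4 | 6.5 |
| theta | 1.00 | 19.6 | 30.2 |
| theta | 2.50 | 30.6 | 23.9 |
| theta | 3.00 | 33.6 | 22.3 |
| theta | 5.00 | 40.6 | 15.1 |
| theta | 6.00 | 44.5 | 12.3 |
| theta | 8.00 | 47.6 | 8.8 |
| delta | 0.667 | 20.2 | 36.2 |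
| delta | 1.33 | 28.9 | 33.9 |
| delta | 2.50 | 38.2 | 27.3 |
| delta | 4.00 | 46.1 | 21.7 |
| delta | 8.00 | 57.8 | 11.8 |

(standard deviation of a reading: 0.5 percentage points)



- ratio of isomer of the product to target at 0.25 s
- ratio of isomer of the product to target at 12 s
- ratio of isomer of the product to target at 10 min
- which of isomer of the product and target there is more of at 10 min

I argued that dividing the rate of isomer formation by that of target formation removes time. In zeta, q/p climbs to 0.662 at 1.00 min, a slope of 0.349 min⁻¹, and going back along it to time zero gives the reading 0.313. Call this b, the branching ratio: isomer made per target made at the very start, the selectivity factor of the two routes.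

A colleague objected that reagent might move it. I answered from the readings. Delta holds twice the reagent of zeta, and also more catalyst, yet its first q/p is 0.558 at 0.667 min, the time of the first zeta reading. Theta, which differs from zeta in reagent and not in catalyst, gives 0.649 at 1.00 min, against 0.662 in zeta.

So I carried b and the zeta slope to the flask, which has the catalyst loading of zeta: my own ratios are 0.314 at 0.25 s and 0.383 at 12 s. I set no late figure of my own, but zeta already reads 5.60 at 8.00 min, so I expected isomer ahead.

The forecast differs early, with 0.48 and 0.51, higher than mine, holding that by the second time “isomerisation has barely contributed”. For 10 min it gives 7.4, with isomer of the product ahead.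

The flask gives 0.375 at 0.25 s, 0.418 at 12 s and 6.51 at 10 min, with isomer of the product ahead, 59.5% against 9.14%.

    substrate + reagent ⇌ target (K = 12000 M⁻¹, k = 130 M⁻¹ s⁻¹)
    reagent + free catalyst → spent catalyst (k = 58.4 M⁻¹ s⁻¹)
    target + free catalyst ⇌ isomer of the product + free catalyst, rate k3*[free catalyst]*[target] forward; the back reaction follows from the equilibrium constant (k = 6420 M⁻¹ s⁻¹)
    2 substrate → self-condensation product (k = 35.8 M⁻¹ s⁻¹)
    substrate + reagent ⇌ isomer of the product (K = 9.80 × 10⁵ M⁻¹, k = 48.6 M⁻¹ s⁻¹)

In the flask, reagent used by the isomer-forming step over that used by the target-forming step, forward rates alone, stands at 0.37 at the start and 0.37 at 1.70 min. Carried to a further flask, like this one but with 0.520 equiv of reagent, b and the zeta slope give the same reckoning of 0.314 at 0.25 s, and that further flask stands at 0.375 at 0.25 s and 0.418 at 12 s.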